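**Overview**

- Cuts: first the phenol O–Si bond; then, in one operation, the bond from the exocyclic arylidene CH to the syringyl ring and the ring bond C3–C4; the enyne left over is cut at its ester C–O bond.
- Enabling feature: in the lactone ring (O1, C2 carbonyl, C3, C4, C5) the exocyclic C3=CH–aryl unit has its aryl cis to C4, and C4 carries only H and a CH2–aryl group. This is the pattern left by syn aryl–metal addition to a terminal ynoate, 5-exo capture by a cinnamyl alkene and protonation at the benzylic carbon.
- Forward: both arenes are bought. Propiolic acid is esterified with 3,4,5-trimethoxycinnamyl alcohol, a silyl-protected syringylboronic acid is made from the bromophenol, and the butyrolactone, the only ring made, closes at C3–C4 in the rhodium step. Desilylation ends the route.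
- Stereochemistry: C4 (S) is set in the alkene insertion by a chiral diene on rhodium; the E arylidene follows from the syn addition; neither is touched afterwards.

Key step: step 6

Assumption: the (1R,4R) enantiomer of the diene ligand is taken to deliver the 4S lactone; the sense of induction depends only on the ligand, so if the first run shows the opposite sense the (1S,4S) ligand is used with nothing else changed. The phenol is carried as its triisopropylsilyl ether, which should tolerate n-BuLi and warm aqueous hydroxide better than a smaller silyl group.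

**Route**

Step 1
Reactants: 1 (E)-3,4,5-trimethoxycinnamic acid
Product: 2 methyl (E)-3-(3,4,5-trimethoxyphenyl)prop-2-enoate
Conditions: MeOH, H2SO4 (cat.), reflux
Reagents that add atoms: methanol, CO
Why: Fischer esterification driven by excess methanol; the alkene and the aryl methyl ethers are inert to it.

Step 2
Reactants: 2 methyl (E)-3-(3,4,5-trimethoxyphenyl)prop-2-enoate
Product: 3 (E)-3-(3,4,5-trimethoxyphenyl)prop-2-en-1-ol
Conditions: i-Bu2AlH (2.5 equiv), CH2Cl2, −78 to 0 °C; aq. potassium sodium tartrate
Reagents that add atoms: none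
Why: 1,2-reduction of a conjugated ester by the aluminium hydride gives the allylic alcohol without touching the alkene, so the E geometry is kept.

Step 3
Reactants: 3 (E)-3-(3,4,5-trimethoxyphenyl)prop-2-en-1-ol; 4 propiolic acid
Product: 6 (E)-3-(3,4,5-trimethoxyphenyl)prop-2-en-1-yl prop-2-ynoate, via O-propioloyl dicyclohexylisourea 5 (not isolated)
Conditions: DCC (1.1 equiv), DMAP (5 mol%), CH2Cl2, −20 to 0 °C
Reagents that add atoms: none
Why: Steglich esterification, in which the carbodiimide activates the acid and the primary allylic alcohol is acylated; low temperature and low DMAP loading keep nucleophiles from adding to the terminal ynoate.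

Step 4
Reactants: 7 4-bromo-2,6-dimethoxyphenol
Product: 8 (4-bromo-2,6-dimethoxyphenoxy)triisopropylsilane
Conditions: TIPSOTf (1.2 equiv), 2,6-lutidine, CH2Cl2, 0 °C to rt
Reagents that add atoms: triisopropylsilyl trifluoromethanesulfonate, CC(C)[Si](C(C)C)(C(C)C)OS(=O)(=O)C(F)(F)F
Why: O-silylation with a silyl triflate, reactive enough for a phenol flanked by two methoxy groups.

Step 5
Reactants: 8 (4-bromo-2,6-dimethoxyphenoxy)triisopropylsilane
Product: 11 [3,5-dimethoxy-4-(triisopropylsilyloxy)phenyl]boronic acid, via aryllithium 9 (not isolated), via lithium aryltriisopropoxyborate 10 (not isolated)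
Conditions: n-BuLi (1.05 equiv), THF, −78 °C; B(Oi-Pr)3, −78 °C to rt; aq. HCl (1 M), 0 °C
Reagents that add atoms: triisopropyl borate, CC(C)OB(OC(C)C)OC(C)C; water, O
Why: bromine–lithium exchange at −78 °C is faster than any attack on the hindered silyl ether, and electrophilic borylation of the aryllithium followed by mild hydrolysis of the ate complex gives the boronic acid.

Step 6
Reactants: 6 (E)-3-(3,4,5-trimethoxyphenyl)prop-2-en-1-yl prop-2-ynoate; 11 [3,5-dimethoxy-4-(triisopropylsilyloxy)phenyl]boronic acid
Product: 12 (3E,4S)-3-[3,5-dimethoxy-4-(triisopropylsilyloxy)benzylidene]-4-(3,4,5-trimethoxybenzyl)oxolan-2-one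
Conditions: [RhCl(C2H4)2]2 (2.5 mol%), (1R,4R)-2,5-diphenylbicyclo[2.2.2]octa-2,5-diene (5.5 mol%), aq. KOH (20 mol%), 11 (2.5 equiv), 1,4-dioxane/H2O (10:1), 40 °C, 6 added over 6 h by syringe pump
Reagents that add atoms: none
Why: Proposed new method: transmetalation of 11 to the hydroxo complex of monovalent rhodium gives an aryl–rhodium species that adds syn across the terminal ynoate of 6 (aryl to the CH terminus, rhodium to the carbon alpha to the ester); the alkenyl–rhodium then inserts the cinnamyl alkene, and water protonates the resulting eta-3 benzyl–rhodium to the CH2–aryl group and returns the rhodium hydroxide. The closest known reaction type is the chiral-diene/rhodium-catalysed asymmetric arylative cyclization of alkyne-tethered electron-poor alkenes with arylboronic acids, together with the aryl–rhodium addition to terminal alkynes that starts rhodium–diene alkyne polymerization; a terminal propiolate, an ester tether and a styrene acceptor ending in protonolysis have not been combined. The butyrolactone closes by 5-exo-trig migratory insertion that forms C3–C4, the three-atom ester tether and the benzylic stabilization of rhodium disfavouring the 6-endo mode. C4 is the only new stereocentre and is set in this insertion, the C2-symmetric diene on rhodium choosing the alkene face, while the E arylidene is the direct outcome of syn addition with retention at the alkenyl carbon. The step needs aryl delivery to the alkyne terminus (secured by ester polarization and the unsubstituted terminus), cyclization faster than a second alkyne insertion (secured by slow addition of 6 into excess 11, so that rhodium rests as the aryl species) and protonolysis faster than beta-hydride elimination at C4–H (favoured by the chelating diene, which leaves the eta-3 benzyl complex no open cis site, and by the aqueous medium). The trisubstituted arylidene lactone formed should be too hindered to take up a second aryl group, and the silyl ether, lactone and methyl ethers should be inert to the mild aqueous base.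

Step 7
Reactants: 12 (3E,4S)-3-[3,5-dimethoxy-4-(triisopropylsilyloxy)benzylidene]-4-(3,4,5-trimethoxybenzyl)oxolan-2-one
Product: 13 (3E,4S)-3-(4-hydroxy-3,5-dimethoxybenzylidene)-4-(3,4,5-trimethoxybenzyl)oxolan-2-one (target)
Conditions: TBAF (1.2 equiv), AcOH (1.5 equiv), THF, 0 °C
Reagents that add atoms: none
Why: fluoride-mediated desilylation of an aryl silyl ether, buffered by acetic acid so that the phenoxide is protonated at once; C4–H sits on the carbon next to the alpha carbon and is not activated by the carbonyl, so the stereocentre and the E alkene should be unaffected.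

**Compound list**

1 | (E)-3,4,5-trimethoxycinnamic acid | COc1cc(/C=C/C(=O)O)cc(OC)c1OC | starting material
2 | methyl (E)-3-(3,4,5-trimethoxyphenyl)prop-2-enoate | COC(=O)/C=C/c1cc(OC)c(OC)c(OC)c1 | intermediate
3 | (E)-3-(3,4,5-trimethoxyphenyl)prop-2-en-1-ol | COc1cc(/C=C/CO)cc(OC)c1OC | intermediate
4 | propiolic acid | C#CC(=O)O | starting material
5 | O-propioloyl-N,N'-dicyclohexylisourea (not isolated) | C#CC(=O)OC(=NC1CCCCC1)NC1CCCCC1 | intermediate
6 | (E)-3-(3,4,5-trimethoxyphenyl)prop-2-en-1-yl prop-2-ynoate | C#CC(=O)OC/C=C/c1cc(OC)c(OC)c(OC)c1 | intermediate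
7 | 4-bromo-2,6-dimethoxyphenol | COc1cc(Br)cc(OC)c1O | starting material
8 | (4-bromo-2,6-dimethoxyphenoxy)triisopropylsilane | COc1cc(Br)cc(OC)c1O[Si](C(C)C)(C(C)C)C(C)C | intermediate
9 | [3,5-dimethoxy-4-(triisopropylsilyloxy)phenyl]lithium (not isolated) | [Li]c1cc(OC)c(O[Si](C(C)C)(C(C)C)C(C)C)c(OC)c1 | intermediate
10 | lithium [3,5-dimethoxy-4-(triisopropylsilyloxy)phenyl]triisopropoxyborate (not isolated) | [Li+].CC(C)O[B-](OC(C)C)(OC(C)C)c1cc(OC)c(O[Si](C(C)C)(C(C)C)C(C)C)c(OC)c1 | intermediate
11 | [3,5-dimethoxy-4-(triisopropylsilyloxy)phenyl]boronic acid | COc1cc(B(O)O)cc(OC)c1O[Si](C(C)C)(C(C)C)C(C)C | intermediate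
12 | (3E,4S)-3-[3,5-dimethoxy-4-(triisopropylsilyloxy)benzylidene]-4-(3,4,5-trimethoxybenzyl)oxolan-2-one | COc1cc(/C=C2/C(=O)OC[C@H]2Cc2cc(OC)c(OC)c(OC)c2)cc(OC)c1O[Si](C(C)C)(C(C)C)C(C)C | intermediate
13 | (3E,4S)-3-(4-hydroxy-3,5-dimethoxybenzylidene)-4-(3,4,5-trimethoxybenzyl)oxolan-2-one | COc1cc(/C=C2/C(=O)OC[C@H]2Cc2cc(OC)c(OC)c(OC)c2)cc(OC)c1O | target

**Step count**

Total: 7 steps. Longest linear sequence: 5 steps (steps 1, 2, 3, 6, 7); the boronic acid branch (steps 4, 5) joins at step 6.

**Steps most likely to fail**

Step 6. What may go wrong: oligomerization of the terminal ynoate through alkynyl–rhodium formation or repeated alkyne insertion, beta-hydride elimination from the benzyl–rhodium intermediate with loss of the C4 stereocentre, or weak facial selectivity in the alkene insertion. The fallback uses only known reaction types (auxiliary-controlled alkylation, then aldol condensation); it sets out from acid 1, takes its aldehyde partner from bromide 8, and comes back at lactone 12.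
- Acid 1 is hydrogenated (H2, palladium on carbon, EtOAc) to 3-(3,4,5-trimethoxyphenyl)propanoic acid F1.
- Pivaloyl chloride and Et3N in THF convert it into the mixed pivalic anhydride F2, which acylates (R)-4-benzyl-2-oxazolidinone in the presence of LiCl to give the imide F3.
- Evans alkylation (NaN(SiMe3)2, THF, −78 °C, then tert-butyl bromoacetate) should give the (S)-configured tert-butyl succinate imide F4, the benzyl group of the auxiliary shielding one face of the chelated enolate.
- LiBH4 (THF, one equivalent of water, 0 °C) removes the auxiliary reductively to give tert-butyl (3S)-4-hydroxy-3-(3,4,5-trimethoxybenzyl)butanoate F5, and TFA in CH2Cl2 closes (4S)-4-(3,4,5-trimethoxybenzyl)oxolan-2-one F6.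
- Bromide 8 is lithiated as in step 5 (aryllithium 9) and quenched with DMF to give 3,5-dimethoxy-4-(triisopropylsilyloxy)benzaldehyde F7.
- The lithium enolate of F6 (LiN(SiMe3)2, THF, −78 °C) is added to F7 to give the aldol adduct F8 (3,4-trans expected, carbinol epimers). Mesylation (MsCl, Et3N, CH2Cl2, 0 °C) gives the methanesulfonate F9, and DBU eliminates it (E1cB) to the thermodynamically preferred E-arylidene lactone 12.

Step 3. What may go wrong: conjugate addition of the alcohol, DMAP or the urea to the activated terminal ynoate, and base-induced oligomerization of propiolic acid, so that the acid is consumed before acylation. The fallback masks the alkyne terminus; it sets out from alcohol 3 and comes back at enyne 6. Alcohol 3 is esterified with commercial 3-(trimethylsilyl)propiolic acid (DCC, DMAP, CH2Cl2, 0 °C), where the silyl group blocks the beta carbon and removes the acidic C–H, to give (E)-3-(3,4,5-trimethoxyphenyl)prop-2-en-1-yl 3-(trimethylsilyl)prop-2-ynoate F10. Buffered fluoride (TBAF, AcOH, THF, −20 °C) then cleaves the C–Si bond to give 6.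

Step 5. What may go wrong: incomplete bromine–lithium exchange, butylation of the aryllithium by the bromobutane formed, or protodeboronation of the electron-rich boronic acid during acidic work-up and isolation. The fallback replaces the organolithium by a palladium-catalysed borylation; it sets out from bromide 8 and comes back at boronic acid 11. Miyaura borylation of 8 (bis(pinacolato)diboron, PdCl2(dppf), KOAc, 1,4-dioxane, 80 °C) gives 2-[3,5-dimethoxy-4-(triisopropylsilyloxy)phenyl]-4,4,5,5-tetramethyl-1,3,2-dioxaborolane F11, a stable compound that can be purified on silica. Oxidative removal of the pinacol (NaIO4, NH4OAc, acetone/H2O, rt) then frees 11.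

**Further compounds**

F1 | step 6 | 3-(3,4,5-trimethoxyphenyl)propanoic acid | COc1cc(CCC(=O)O)cc(OC)c1OC
F2 | step 6 | 3-(3,4,5-trimethoxyphenyl)propanoic pivalic anhydride | COc1cc(CCC(=O)OC(=O)C(C)(C)C)cc(OC)c1OC
F3 | step 6 | (4R)-4-benzyl-3-[3-(3,4,5-trimethoxyphenyl)propanoyl]-1,3-oxazolidin-2-one | COc1cc(CCC(=O)N2[C@H](Cc3ccccc3)COC2=O)cc(OC)c1OC
F4 | step 6 | tert-butyl (3S)-4-[(4R)-4-benzyl-2-oxo-1,3-oxazolidin-3-yl]-4-oxo-3-(3,4,5-trimethoxybenzyl)butanoate | CC(C)(C)OC(=O)C[C@H](Cc1cc(OC)c(OC)c(OC)c1)C(=O)N1[C@H](Cc2ccccc2)COC1=O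
F5 | step 6 | tert-butyl (3S)-4-hydroxy-3-(3,4,5-trimethoxybenzyl)butanoate | CC(C)(C)OC(=O)C[C@H](Cc1cc(OC)c(OC)c(OC)c1)CO
F6 | step 6 | (4S)-4-(3,4,5-trimethoxybenzyl)oxolan-2-one | O=C1C[C@H](Cc2cc(OC)c(OC)c(OC)c2)CO1
F7 | step 6 | 3,5-dimethoxy-4-(triisopropylsilyloxy)benzaldehyde | COc1cc(C=O)cc(OC)c1O[Si](C(C)C)(C(C)C)C(C)C
F8 | step 6 | (4S)-3-{hydroxy[3,5-dimethoxy-4-(triisopropylsilyloxy)phenyl]methyl}-4-(3,4,5-trimethoxybenzyl)oxolan-2-one (C3 and carbinol centres as formed) | COc1cc(C(O)C2C(=O)OC[C@H]2Cc2cc(OC)c(OC)c(OC)c2)cc(OC)c1O[Si](C(C)C)(C(C)C)C(C)C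
F9 | step 6 | [3,5-dimethoxy-4-(triisopropylsilyloxy)phenyl][(4S)-2-oxo-4-(3,4,5-trimethoxybenzyl)oxolan-3-yl]methyl methanesulfonate | COc1cc(C(OS(C)(=O)=O)C2C(=O)OC[C@H]2Cc2cc(OC)c(OC)c(OC)c2)cc(OC)c1O[Si](C(C)C)(C(C)C)C(C)C
F10 | step 3 | (E)-3-(3,4,5-trimethoxyphenyl)prop-2-en-1-yl 3-(trimethylsilyl)prop-2-ynoate | C[Si](C)(C)C#CC(=O)OC/C=C/c1cc(OC)c(OC)c(OC)c1
F11 | step 5 | 2-[3,5-dimethoxy-4-(triisopropylsilyloxy)phenyl]-4,4,5,5-tetramethyl-1,3,2-dioxaborolane | COc1cc(B2OC(C)(C)C(C)(C)O2)cc(OC)c1O[Si](C(C)C)(C(C)C)C(C)C
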